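I began at the late end of the epsilon run: open intermediate stood at 67.1% at 20.0 min, then fell to 39.7% at 60.0 min while product rose to 49.1%. So in epsilon the level of open intermediate showed both how far the substrate had opened and how much had gone on.

| flask | substrate | coupling partner | free catalyst | impurity | temperature | remark | time |
|---|---|---|---|---|---|---|---|
| beta | 0.020 M | 0.030 M (fed, over 80 min) | 3.5 mM | 1.5 mM | 0 °C | run made earlier |  |
| epsilon | 0.020 M | 0.030 M (fed, over 80 min) | 18 mM | 1.5 mM | 15 °C | run made earlier |  |
| south | 0.020 M | 0.0300 M (fed, over 150 min) | 12 mM | 1.5 mM |  | at 5 °C throughout | 3.0 h |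
| south-east | 0.020 M | 0.0300 M (fed, over 80 min) | 2.8 mM | 1.5 mM |  | at 5 °C until 80 min, from then on at 25 °C | 3.0 h |

| run | time / min | open intermediate / % | product / % |
|---|---|---|---|
| beta | 6.00 | 3.0 | 0 |
| beta | 20.0 | 9.7 | 1.4 |
| beta | 30.0 | 14.2 | 0.3 |
| beta | 50.0 | 21.3 | 0.6 |
| beta | 60.0 | 24.7 | 1.8 |
| beta | 90.0 | 32.2 | 3.2 |
| epsilon | 5.00 | 45.8 | 0.2 |
| epsilon | 8.00 | 54.3 | 1.1 |
| epsilon | 12.0 | 62.6 | 1.2 |
| epsilon | 20.0 | 67.1 | 6.8 |
| epsilon | 30.0 | 63.2 | 18.0 |
| epsilon | 60.0 | 39.7 | 49.1 |

(readings scatter by 1 percentage point)

* which one finishes higher in amount of open intermediate, in percent of the substrate charged ("neither" within 2 percentage points) (south / south-east / neither)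
* amount of open intermediate at the end, in percent of the substrate charged, south
* amount of open intermediate at the end, in percent of the substrate charged, south-east

Opening was what I read first. I assumed that each impurity takes one catalyst, which leaves a working catalyst W, the charge minus the impurity, and I treated opening as pseudo-first-order in substrate with rate constant kW. Beta's early slope gave k = 146 M⁻¹ h⁻¹ at 0 °C, and epsilon's first reading gave 445 M⁻¹ h⁻¹ at 15 °C. Interpolating on a log scale gave 211 M⁻¹ h⁻¹ at 5 °C. My carried quantity is the opening half-life τ, equal to ln 2 divided by kW, the time in which working catalyst opens half the remaining substrate. At 5 °C, south has W = 10.5 mM and τ = 18.7 min, while south-east has W = 1.30 mM and τ = 151 min.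

Then I drew the curves. Epsilon's highest reading came after about 3.53 half-lives, and if that count carried over, though the temperature and the feed differ, the knee of south lay near 66.0 min, with a decline after it. On this reckoning the substrate of south-east starts by falling at a fractional rate of 0.00457 min⁻¹, and at its warming at 80 min the flask should keep 69.3% of its substrate. Going round once more, I put that remainder into the warm stretch of south-east, where extrapolated k gives τ = 34.1 min, and 9.06% should stay unopened at the end. Beta, with a working catalyst of 2.00 mM at 0 °C, had shown 3.2% product at 90.0 min; south-east has less working catalyst but is warmed, and on that judgement I expected it to finish higher than south, without a close figure for either level.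

The forecast said south-east, with 28% for south and 42% for south-east, holding for south-east that “with little catalyst the drain is slow”.

The flask gave south-east, with 23.0% in south and 60.5% in south-east, and the south-east figure stands 18 percentage points above the forecast's.

    substrate + free catalyst → free catalyst + open intermediate (k = 250 M⁻¹ h⁻¹, Ea = 58.0 kJ mol⁻¹)
    coupling partner + catalyst intermediate → free catalyst + product (k = 240 M⁻¹ h⁻¹, Ea = 37.0 kJ mol⁻¹)
    free catalyst + open intermediate ⇌ catalyst intermediate (K = 32.0 M⁻¹, k = 250 M⁻¹ h⁻¹, Ea = 54.0 kJ mol⁻¹, ΔH = −15.0 kJ mol⁻¹)
    free catalyst + impurity → spent catalyst (k = 1.30 × 10⁵ M⁻¹ h⁻¹, Ea = 47.0 kJ mol⁻¹)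
    (constants at 5 °C)

In south-east at its first temperature the half-life of free catalyst against impurity, by that path alone with the charges held, was 0.21 min, far shorter than τ. Spent catalyst stood at 53.6% of the catalyst charged at 1.33 h, with 66.4% of substrate left against the 69.3% reckoned from τ. The neighbour flask, south with 0.0048 M of free catalyst, has W = 3.30 mM and τ = 59.7 min, so 12.4% of its substrate should remain after 3.0 h. It holds 12.3% substrate, 53.5% open intermediate and 31.5% product.

The readings stem from a simulated flask from invented constants, noise included.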